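(The data are calculated on assumed constants; the scatter is artificial.)

Amounts first: the midnight run charged 0.11 M of Q and 0.15 M of J, and what was read is L.

| flask | Q | J | remark | time |
|---|---|---|---|---|
| midnight | 0.11 M | 0.15 M | run made earlier |  |
| maple | 0.20 M | 0.150 M |  | 12 min |
| ash | 0.10 M | 0.500 M |  | 12 min |
| alder | 0.10 M | 0.150 M |  | 12 min |
| larch | 0.20 M | 0.500 M |  | 12 min |

midnight run (percent of the Q charged)

| time / min | L / % |
|---|---|
| 0.417 | 11.4 |
| 0.833 | 17.8 |
| 1.33 | 23.5 |
| 1.50 | 24.9 |
| 2.00 | 28.3 |
| 2.50 | 32.0 |

(each reading ± 0.5 percentage points)

- what was read earlier has a scatter of 0.5 percentage points, one standard deviation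

1. ranking by amount of L, in percent of the Q charged, from high to low, at 12 min (maple / ash / alder / larch)
2. the same order at 2.5 min (maple / ash / alder / larch)
3. the amount of L, in percent of the Q charged of the flask you put first, at 12 min
4. the amount of L, in percent of the Q charged of the flask you put last, at 12 min

In the first instants of the midnight run, L forms at 0.273 min⁻¹ of the Q charged, reckoned over the first 0.417 min. In the middle, from 1.50 min to 2.50 min, the speed read is 0.0710 min⁻¹, a fall by a factor of 3.85. At 2.00 min the run holds 0.0311 M of L. If one Q and one J stood behind each L, that would leave 0.0789 M of Q and 0.119 M of J, and a rate proportional to cQ times cJ would have fallen by 1.76. The fall read is larger, so we reckon that a second path removes Q and J without giving L.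

One run cannot show how much J that path takes. We commit to two J per Q, which is a guess, and under it the path gains on L as cJ rises. The loss of Q that brings cQ times cJ down by the factor read is 0.0219 M, which leaves cJ at 0.0752 M. Over that stretch cJ averages 0.113 M. L against loss, times this mean, gives 0.160 M, the split concentration: the cJ at which L and the loss take Q equally fast, a selectivity factor written as a concentration and a reading with the scatter of the data. L's share of the Q reacting is then split/(split+cJ).

At the start this share is 51.7% in alder and maple, and 24.3% in ash and larch. Each Q used costs two minus the share in J. At this share alder needs 0.148 M of J for all its Q and has 0.150 M, so J sets no cap on L in alder. We put alder's L near 51.7% as a rough figure, not a bound: the share rises as J falls, while Q may still stand unreacted at 12 min, and these two pull opposite ways. In maple J is the limiting reagent, and at the opening share it carries L to 26.1%. Maple's figure is a floor once its J is used, since the share rises as J falls. Larch has twice the Q of ash on the same J, so its J falls further and we put it above ash. Maple's floor is higher than the opening share of larch. Our order is alder, maple, larch, ash, with ash near 24.3%; for 2.5 min we give no reckoning.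

The forecast differs from ours: it put ash > larch > alder > maple at 12 min and ash > larch > alder > maple at 2.5 min, with 95% first and 50% last at 12 min, assuming that “more J speeds the slow phase”.

The flasks give alder > maple > larch > ash at 12 min, with 52.5% and 23.3%, and alder > larch > maple > ash at 2.5 min.

    Q + J → L (k = 0.0370 M⁻¹ s⁻¹)
    Q + 2 J → G (k = 0.300 M⁻² s⁻¹)

In alder the L step uses Q at 0.82 of the rate of the G step at the start, and at 1.6 of it at 1.62 min. We had put ash near 24.3%, and ash, with Q at 0%, holds 23.3% of L. A neighbour of alder charged with 0.037 M of J has 8.21% of that J left at 12.0 min, and at the mean of its first and last cJ the split concentration gives a share of 88.9%; that flask holds 26.0% of L and 3.97% of G, a share over the run of 86.8%.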